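**Retrosynthetic overview**
1. Target ⇐ base-induced E1cB opening of a bridged methyl ketal ketone (2-oxabicyclo[3.3.1]nonan-7-one); the enone C=C and the side-chain C=O are released together.
2. Bridged ketal ⇐ proposed ketone-templated desilylative ketalization of a pseudo-C2-symmetric trans-3,5-bis(silyloxy) aldol adduct; this differentiation turns the quaternary carbinol carbon into the (S)-stereocentre.
3. Aldol adduct ⇐ C–C bond between the lithium enolate of (10Z,13Z)-nonadeca-10,13-dien-2-one (from linoleoyl chloride) and (3S,5S)-3,5-bis(TBSO)cyclohexanone, whose two carbonyl faces are homotopic.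
4. That ketone ⇐ (−)-quinic acid by 4-deoxygenation and glycol cleavage (chiral pool).
5. Ring order: the carbocycle is carried intact from quinic acid; the only ring formed is the temporary oxane bridge (step 9), which is opened again in step 11.

Assumption: the transient ketal carbon of 13 and 14 is drawn as the anomerically favoured epimer (methoxy axial); it is erased in step 11, so its configuration does not affect the target.

**Route**

Step 1
Reactants: 1 (−)-quinic acid
Product: 2 methyl (−)-quinate
Conditions: MeOH, sulfonic acid resin (H+ form), reflux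
Reagents that add atoms: methanol, CO
Why: Fischer esterification under acid-resin catalysis; no stereocentre is touched.

Step 2
Reactants: 2 methyl (−)-quinate
Product: 3 methyl 3,5-bis-O-(tert-butyldimethylsilyl)quinate
Conditions: TBSCl (2.3 equiv), Et3N, DMAP (cat.), DMF, 0 °C → rt
Reagents that add atoms: tert-butyldimethylsilyl chloride, CC(C)(C)[Si](C)(C)Cl
Why: Regioselective silyl ether formation at the two less hindered secondary hydroxyls (C3, C5); the flanked C4–OH and the tertiary C1–OH react much more slowly.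

Step 3
Reactants: 3 methyl 3,5-bis-O-(tert-butyldimethylsilyl)quinate
Product: 4 methyl 3,5-bis-O-(tert-butyldimethylsilyl)-4-O-(1H-imidazol-1-ylcarbonothioyl)quinate
Conditions: 1,1'-thiocarbonyldiimidazole, CH2Cl2, rt
Reagents that add atoms: 1,1'-thiocarbonyldiimidazole, S=C(n1ccnc1)n1ccnc1
Why: Thioacylation of the only free secondary hydroxyl (C4) prepares a Barton–McCombie deoxygenation; the tertiary hydroxyl does not react.

Step 4
Reactants: 4 methyl 3,5-bis-O-(tert-butyldimethylsilyl)-4-O-(1H-imidazol-1-ylcarbonothioyl)quinate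
Product: 5 methyl (3S,5S)-3,5-bis[(tert-butyldimethylsilyl)oxy]-1-hydroxycyclohexane-1-carboxylate
Conditions: Bu3SnH, AIBN (cat.), PhMe, 90 °C
Reagents that add atoms: none
Why: Barton–McCombie radical deoxygenation removes the C4 oxygen before any polyene is present, leaving the trans-3,5-bis(silyloxy) ring in which C1 is no longer a stereocentre.

Step 5
Reactants: 5 methyl (3S,5S)-3,5-bis[(tert-butyldimethylsilyl)oxy]-1-hydroxycyclohexane-1-carboxylate
Product: 6 (3S,5S)-3,5-bis[(tert-butyldimethylsilyl)oxy]-1-(hydroxymethyl)cyclohexan-1-ol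
Conditions: NaBH4, EtOH, 0 °C → rt
Reagents that add atoms: none
Why: Borohydride reduction of the activated α-hydroxy ester gives the 1,2-diol without touching the silyl ethers.

Step 6
Reactants: 6 (3S,5S)-3,5-bis[(tert-butyldimethylsilyl)oxy]-1-(hydroxymethyl)cyclohexan-1-ol
Product: 7 (3S,5S)-3,5-bis[(tert-butyldimethylsilyl)oxy]cyclohexan-1-one
Conditions: NaIO4, THF/H2O, 0 °C → rt
Reagents that add atoms: none
Why: Malaprade periodate glycol cleavage gives the C2-symmetric trans ketone, whose two carbonyl faces are homotopic.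

Step 7
Reactants: 8 linoleoyl chloride [(9Z,12Z)-octadeca-9,12-dienoyl chloride]
Product: 9 (10Z,13Z)-nonadeca-10,13-dien-2-one
Conditions: MeMgBr (1.05 equiv), Fe(acac)3 (3 mol %), THF, −78 °C
Reagents that add atoms: methylmagnesium bromide, C[Mg]Br
Why: Iron-catalysed Grignard acylation of the acid chloride stops at the ketone and leaves the skipped Z,Z-diene untouched.

Step 8
Reactants: 9 (10Z,13Z)-nonadeca-10,13-dien-2-one; 7 (3S,5S)-3,5-bis[(tert-butyldimethylsilyl)oxy]cyclohexan-1-one
Product: 11 (10Z,13Z)-1-[(3S,5S)-3,5-bis[(tert-butyldimethylsilyl)oxy]-1-hydroxycyclohexyl]nonadeca-10,13-dien-2-one, via lithium enolate 10 (not isolated)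
Conditions: LiN(iPr)2 (LDA, 1.0 equiv), THF, −78 °C; then 7, −78 °C; AcOH quench at −78 °C
Reagents that add atoms: lithium diisopropylamide, CC(C)N([Li])C(C)C (supplies the lithium of 10; nothing from it remains in 11)
Why: Kinetic lithium enolate (methyl side) aldol addition to a ketone; because 7 is C2-symmetric, attack on either face gives the same single adduct, so no diastereomer problem arises and the new carbinol carbon is not yet a stereocentre.

Step 9
Reactants: 11 (10Z,13Z)-1-[(3S,5S)-3,5-bis[(tert-butyldimethylsilyl)oxy]-1-hydroxycyclohexyl]nonadeca-10,13-dien-2-one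
Product: 13 bridged methyl ketal diol (1S,3S,5S,7S)-3-[(8Z,11Z)-heptadeca-8,11-dien-1-yl]-3-methoxy-2-oxabicyclo[3.3.1]nonane-5,7-diol, via triol 12 (not isolated)
Conditions: TsOH·H2O (0.2 equiv), MeOH, 0 °C → rt; concentrate; PPTS (cat.), 4 Å MS, CH2Cl2, rt
Reagents that add atoms: methanol, CO
Why: Proposed new method: acidic methanolysis removes both silyl groups and the side-chain ketone is then trapped as a six-membered mixed methyl ketal by the one ring hydroxyl that is cis (1,3-diaxial) to the CH2C(=O) arm, since the trans hydroxyl cannot bridge, so the substrate's own ketone tells the two diastereotopic carbinols apart and fixes the quaternary carbon as a stereocentre with the free secondary OH cis to the tertiary OH (methoxy axial by the anomeric effect); closest known reaction type is Fischer-type intramolecular ketalization of δ-hydroxy ketones to 2-methoxyoxanes and bridged 2-oxabicyclo[3.3.1]nonane ketal formation, not yet used to differentiate the ends of a pseudo-C2-symmetric 1,3-diol.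

Step 10
Reactants: 13 bridged methyl ketal diol
Product: 14 (1R,3S,5R)-3-[(8Z,11Z)-heptadeca-8,11-dien-1-yl]-5-hydroxy-3-methoxy-2-oxabicyclo[3.3.1]nonan-7-one
Conditions: (nPr4N)RuO4 (5 mol %), NMO (1.5 equiv), 4 Å MS, CH2Cl2, rt
Reagents that add atoms: none
Why: Ley–Griffith oxidation of the only secondary alcohol under neutral conditions; the tertiary alcohol, the ketal and the skipped diene are inert (the descriptor changes at C1 and C5 are formal).

Step 11
Reactants: 14 bridged methyl ketal ketone
Product: 15 (S)-5-hydroxy-5-[(10Z,13Z)-2-oxononadeca-10,13-dien-1-yl]cyclohex-2-en-1-one (target)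
Conditions: DBU (0.3 equiv), CH2Cl2, −20 → 0 °C; pH 7 buffer quench
Reagents that add atoms: none
Why: E1cB β-elimination (retro-oxa-Michael): in the locked bicycle the ketal C–O bond is axial and aligned with the enolate while the tertiary hydroxyl is equatorial, so only the bridge oxygen leaves, the released methyl hemiketal oxide collapses to the side-chain ketone and methanol, and the quaternary stereocentre is untouched.

**Compound list**

1 | (−)-quinic acid, (1S,3R,4S,5R)-1,3,4,5-tetrahydroxycyclohexane-1-carboxylic acid | OC(=O)[C@]1(O)C[C@@H](O)[C@@H](O)[C@H](O)C1 | starting material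
2 | methyl (−)-quinate | COC(=O)[C@]1(O)C[C@@H](O)[C@@H](O)[C@H](O)C1 | intermediate
3 | methyl 3,5-bis-O-(tert-butyldimethylsilyl)quinate (1-OH and 4-OH free) | COC(=O)[C@]1(O)C[C@@H](O[Si](C)(C)C(C)(C)C)[C@@H](O)[C@H](O[Si](C)(C)C(C)(C)C)C1 | intermediate
4 | methyl 3,5-bis-O-(tert-butyldimethylsilyl)-4-O-(1H-imidazol-1-ylcarbonothioyl)quinate | COC(=O)[C@]1(O)C[C@@H](O[Si](C)(C)C(C)(C)C)[C@@H](OC(=S)n2ccnc2)[C@H](O[Si](C)(C)C(C)(C)C)C1 | intermediate
5 | methyl (3S,5S)-3,5-bis[(tert-butyldimethylsilyl)oxy]-1-hydroxycyclohexane-1-carboxylate (trans-3,5) | COC(=O)C1(O)C[C@@H](O[Si](C)(C)C(C)(C)C)C[C@H](O[Si](C)(C)C(C)(C)C)C1 | intermediate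
6 | (3S,5S)-3,5-bis[(tert-butyldimethylsilyl)oxy]-1-(hydroxymethyl)cyclohexan-1-ol | OCC1(O)C[C@@H](O[Si](C)(C)C(C)(C)C)C[C@H](O[Si](C)(C)C(C)(C)C)C1 | intermediate
7 | (3S,5S)-3,5-bis[(tert-butyldimethylsilyl)oxy]cyclohexan-1-one (C2-symmetric, trans) | O=C1C[C@@H](O[Si](C)(C)C(C)(C)C)C[C@H](O[Si](C)(C)C(C)(C)C)C1 | intermediate
8 | linoleoyl chloride, (9Z,12Z)-octadeca-9,12-dienoyl chloride | CCCCC/C=C\C/C=C\CCCCCCCC(Cl)=O | starting material
9 | (10Z,13Z)-nonadeca-10,13-dien-2-one | CCCCC/C=C\C/C=C\CCCCCCCC(C)=O | intermediate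
10 | lithium (10Z,13Z)-nonadeca-1,10,13-trien-2-olate (kinetic enolate of 9) | CCCCC/C=C\C/C=C\CCCCCCCC(=C)O[Li] | intermediate
11 | (10Z,13Z)-1-[(3S,5S)-3,5-bis[(tert-butyldimethylsilyl)oxy]-1-hydroxycyclohexyl]nonadeca-10,13-dien-2-one | CCCCC/C=C\C/C=C\CCCCCCCC(=O)CC1(O)C[C@@H](O[Si](C)(C)C(C)(C)C)C[C@H](O[Si](C)(C)C(C)(C)C)C1 | intermediate
12 | (10Z,13Z)-1-[(3S,5S)-1,3,5-trihydroxycyclohexyl]nonadeca-10,13-dien-2-one | CCCCC/C=C\C/C=C\CCCCCCCC(=O)CC1(O)C[C@@H](O)C[C@H](O)C1 | intermediate
13 | (1S,3S,5S,7S)-3-[(8Z,11Z)-heptadeca-8,11-dien-1-yl]-3-methoxy-2-oxabicyclo[3.3.1]nonane-5,7-diol (5-OH tertiary bridgehead; 7-OH secondary, exo; 3-OMe axial) | CCCCC/C=C\C/C=C\CCCCCCC[C@@]1(OC)C[C@]2(O)C[C@@H](O)C[C@@H](C2)O1 | intermediate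
14 | (1R,3S,5R)-3-[(8Z,11Z)-heptadeca-8,11-dien-1-yl]-5-hydroxy-3-methoxy-2-oxabicyclo[3.3.1]nonan-7-one | CCCCC/C=C\C/C=C\CCCCCCC[C@@]1(OC)C[C@]2(O)CC(=O)C[C@@H](C2)O1 | intermediate
15 | (S)-5-hydroxy-5-[(10Z,13Z)-2-oxononadeca-10,13-dien-1-yl]cyclohex-2-en-1-one | CCCCC/C=C\C/C=C\CCCCCCCC(=O)C[C@@]1(O)CC=CC(=O)C1 | target

**Step count and risks**

Total step count: 11. Longest linear sequence: 10 steps (steps 1–6 and 8–11 from quinic acid; step 7 is a one-step side branch).

Three steps most likely to fail:

Step 9 (the proposed new step). The strained bridged ketal may not close cleanly (stopping at the hemiketal or the open dimethyl ketal), or the acid may dehydrate the tertiary aldol. The fallback uses only known chemistry, sets out from 11 and comes back at 15. HF·pyridine in THF/pyridine removes both silyl groups to give triol 12, isolated this time. PhB(OH)2 with MgSO4 in CH2Cl2 ties the tertiary hydroxyl and the cis secondary hydroxyl together as the cyclic phenylboronate F2. MsCl/Et3N then sulfonylates the remaining trans hydroxyl to give the boronate mesylate F3. Work-up with aqueous sorbitol/Na2CO3 strips the boron and leaves the mesylate diol F4. Oxidation with (nPr4N)RuO4/NMO gives the β-mesyloxy ketone F5, which loses methanesulfonic acid on treatment with Et3N at 0 °C to give 15. The differentiation here rests on cis-1,3-diol boronate protection instead of the ketal template.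

Step 8. The basic enolate can enolize 7 (with β-elimination of silanolate), and the tertiary aldolate can revert. The fallback sets out from 9 (with 7) and comes back at 11. Ketone 9 is converted with LiN(iPr)2 and Me3SiCl at −78 °C into the kinetic silyl enol ether trimethyl{[(10Z,13Z)-nonadeca-1,10,13-trien-2-yl]oxy}silane F1. F1 is added to 7 under BF3·OEt2 in CH2Cl2 at −78 °C (Mukaiyama aldol) and gives 11 after aqueous work-up. This replaces the basic lithium enolate by Lewis-acid activation of the electrophile.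

Step 11. The base may go on to expel the tertiary hydroxyl (aromatization to the 3-substituted phenol) or trigger retro-aldol loss of the side chain. The fallback sets out from 14 and comes back at 15. PPTS in wet acetone hydrolyses the ketal to the dihydroxy diketone (10Z,13Z)-1-[(1S,3R)-1,3-dihydroxy-5-oxocyclohexyl]nonadeca-10,13-dien-2-one F6. MsCl/Et3N at −20 °C sulfonylates only its secondary hydroxyl to give the β-mesyloxy ketone F5, which eliminates under the same weak-base conditions to 15. A sulfonate leaving group replaces the alkoxide, so no strong amidine base is needed.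

**Further compounds**

F1 | step 8 | trimethyl{[(10Z,13Z)-nonadeca-1,10,13-trien-2-yl]oxy}silane | CCCCC/C=C\C/C=C\CCCCCCCC(=C)O[Si](C)(C)C
F2 | step 9 | cyclic phenylboronate of 12 (boron bridges the tertiary 1-O and the cis 3-O; 5-OH free) | CCCCC/C=C\C/C=C\CCCCCCCC(=O)C[C@]12C[C@H](C[C@H](O)C1)OB(c3ccccc3)O2
F3 | step 9 | 5-O-methanesulfonate of F2 | CCCCC/C=C\C/C=C\CCCCCCCC(=O)C[C@]12C[C@H](C[C@H](OS(C)(=O)=O)C1)OB(c3ccccc3)O2
F4 | step 9 | (1S,3S,5S)-3,5-dihydroxy-3-[(10Z,13Z)-2-oxononadeca-10,13-dien-1-yl]cyclohexyl methanesulfonate | CCCCC/C=C\C/C=C\CCCCCCCC(=O)C[C@]1(O)C[C@@H](O)C[C@H](OS(C)(=O)=O)C1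
F5 | step 9 | (1R,3S)-3-hydroxy-5-oxo-3-[(10Z,13Z)-2-oxononadeca-10,13-dien-1-yl]cyclohexyl methanesulfonate | CCCCC/C=C\C/C=C\CCCCCCCC(=O)C[C@]1(O)CC(=O)C[C@H](OS(C)(=O)=O)C1
F6 | step 11 | (10Z,13Z)-1-[(1S,3R)-1,3-dihydroxy-5-oxocyclohexyl]nonadeca-10,13-dien-2-one | CCCCC/C=C\C/C=C\CCCCCCCC(=O)C[C@]1(O)CC(=O)C[C@H](O)C1
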